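Everything rests on cutting the pyran ring (ring C) of the flavan between O1 and C8a and between C3 and C4. C8a is the ring-A carbon ortho to C4 and meta to both phenolic oxygens (C5, C7): as a fluoride next to a C4 formyl group it is SNAr-active, and that formyl group then takes the C3 carbanion. One flask thus joins a 2-fluoro-4,6-bis(benzyloxy)benzaldehyde to an open-chain (R)-β-hydroxy-α-methoxyphosphonate (C2 carbinol, C3 at enol-ether level) and gives the flav-3-ene enol ether. Hydride reduction of the derived C3 ketone sets 2,3-cis; the resulting protected epicatechin serves both halves, C4 of one being ionized late for the 4β→6 union with the 8-bromo-capped gallate of the other.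

Key step: step 4

Remark: C1 of the open-chain phosphonate intermediates (the future C3 of the flavan) is a stereocentre of no consequence; its epimers are carried together and it is left undefined in the SMILES, because it becomes sp2 in the key step.

Step 1
Reactants: 1 2,4,6-trifluorobenzaldehyde
Product: 2 4,6-bis(benzyloxy)-2-fluorobenzaldehyde
Conditions: BnOH (2.05 equiv), NaH (2.1 equiv), THF/DMF, −20 °C → rt
Reagents that add atoms: benzyl alcohol, OCc1ccccc1
Why: Twofold nucleophilic aromatic substitution (SNAr): benzyloxide displaces the fluorides para and then ortho to the formyl group, and two equivalents at low temperature should leave the last ortho fluoride, which is less activated once two donor ethers are conjugated with the aldehyde.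

Step 2
Reactants: 3 methyl 3,4-bis(benzyloxy)benzoate; 4 diethyl (methoxymethyl)phosphonate
Product: 5 diethyl {2-[3,4-bis(benzyloxy)phenyl]-1-methoxy-2-oxoethyl}phosphonate (racemic)
Conditions: 4 (2.2 equiv), LiN(i-Pr)2 (2.2 equiv), THF, −78 °C; then 3, −78 → 0 °C; AcOH
Reagents that add atoms: none
Why: Claisen-type C-acylation of the α-lithiated phosphonate by the ester, in which the second equivalent of carbanion deprotonates the β-ketophosphonate formed and so prevents a second addition.

Step 3
Reactants: 5 diethyl {2-[3,4-bis(benzyloxy)phenyl]-1-methoxy-2-oxoethyl}phosphonate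
Product: 6 diethyl {(2R)-2-[3,4-bis(benzyloxy)phenyl]-2-hydroxy-1-methoxyethyl}phosphonate
Conditions: RuCl[(S,S)-TsDPEN](p-cymene) (1 mol %), HCO2H/Et3N (5:2), DMF, 40 °C
Reagents that add atoms: none
Why: Noyori–Ikariya asymmetric transfer hydrogenation of the aryl ketone, in which the (S,S)-ligand should deliver hydride to the carbonyl face that gives the (R)-carbinol (the future C2), while the base-labile C1 centre equilibrates and is lost later anyway.

Step 4
Reactants: 6 diethyl {(2R)-2-[3,4-bis(benzyloxy)phenyl]-2-hydroxy-1-methoxyethyl}phosphonate; 2 4,6-bis(benzyloxy)-2-fluorobenzaldehyde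
Product: 9 (2R)-5,7-bis(benzyloxy)-2-[3,4-bis(benzyloxy)phenyl]-3-methoxy-2H-chromene, via aryl ether aldehyde 7 (not isolated), via cyclic hydroxyphosphonate 8 (not isolated)
Conditions: NaH (1.1 equiv), DMF, 0 °C; 2, 0 → 40 °C; then t-BuOK (1.3 equiv), 40 → 60 °C, same flask
Reagents that add atoms: none
Why: The sodium alkoxide of 6 displaces the fluoride at C8a of 2 by addition–elimination (SNAr), which the ortho formyl group activates and the two benzyloxy groups do not retard because both are meta to C8a, so that aryl ether 7 carries the O1–C8a bond; tert-butoxide then removes the proton at C3 (between phosphorus and the methoxy oxygen), the carbanion adds to the formyl carbon C4 to give alkoxide 8, and syn-elimination of diethyl phosphate leaves the C3=C4 double bond (Horner–Wadsworth–Emmons olefination). The closest known reaction types are the SNAr etherification of ortho-fluorobenzaldehydes and the olefination of aldehydes with α-alkoxyphosphonates to enol ethers, joined here as a polarity-reversed counterpart of the Schweizer chromene annulation. Only ring C is closed, by 6-exo-trig addition of the C3 carbanion to the C4 carbonyl, and the ring imposes the cis olefin geometry. No stereocentre is created: C2 keeps its R configuration because O1 acts as the nucleophile, so the C2–O1 bond is never broken, and C2–H is not acidic under these bases, while the undefined C3 centre of 6 is erased. The step needs O-arylation before carbanion formation, which the order of base addition secures, and ring closure faster than β-elimination of the aryloxide from the C3 carbanion, which the adjacent formyl group held in a six-membered array should secure.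

Step 5
Reactants: 9 (2R)-5,7-bis(benzyloxy)-2-[3,4-bis(benzyloxy)phenyl]-3-methoxy-2H-chromene
Product: 10 (2R)-5,7-bis(benzyloxy)-2-[3,4-bis(benzyloxy)phenyl]chroman-3-one
Conditions: 0.5 M aq. HCl, THF, 0 °C → rt; used at once
Reagents that add atoms: water, O
Why: Acid-catalysed enol ether hydrolysis (protonation at C4, addition of water to the C3 oxocarbenium ion, loss of methanol) should give the C3 ketone under conditions mild and brief enough to leave the enolizable C2 centre and the benzyl ethers untouched.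

Step 6
Reactants: 10 (2R)-5,7-bis(benzyloxy)-2-[3,4-bis(benzyloxy)phenyl]chroman-3-one
Product: 11 (2R,3R)-5,7-bis(benzyloxy)-2-[3,4-bis(benzyloxy)phenyl]chroman-3-ol (5,7,3′,4′-tetra-O-benzyl-(−)-epicatechin)
Conditions: LiBH(s-Bu)3, THF, −78 °C; then H2O
Reagents that add atoms: none
Why: Diastereoselective ketone reduction with a bulky trialkylborohydride: hydride should attack C3 from the equatorial side, anti to the C2 aryl group, so that the new hydroxyl (3R) is axial and cis to ring B.

Step 7
Reactants: 11 5,7,3′,4′-tetra-O-benzyl-(−)-epicatechin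
Product: 12 4β-(2-ethoxyethoxy)-5,7,3′,4′-tetra-O-benzyl-(−)-epicatechin (ether at C4 trans to the 3-hydroxyl)
Conditions: DDQ (2 equiv), 2-ethoxyethanol (5 equiv), CH2Cl2, rt
Reagents that add atoms: 2-ethoxyethanol, CCOCCO
Why: Benzylic oxidation with DDQ: hydride abstraction from C4 gives a cation stabilized by the 5- and 7-oxygens of ring A, which the alcohol should trap trans to the 3-hydroxyl, and this C4 configuration is not critical because the centre is ionized again in step 11.

Step 8
Reactants: 12 4β-(2-ethoxyethoxy)-5,7,3′,4′-tetra-O-benzyl-(−)-epicatechin; 13 3,4,5-tris(benzyloxy)benzoic acid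
Product: 14 4β-(2-ethoxyethoxy)-5,7,3′,4′-tetra-O-benzyl-(−)-epicatechin 3-O-[3,4,5-tris(benzyloxy)benzoate]
Conditions: DCC, DMAP (cat.), CH2Cl2, rt
Reagents that add atoms: none
Why: Steglich esterification of the secondary 3-hydroxyl with the protected gallic acid under neutral conditions, which touches no stereocentre and spares the acid-labile C4 ether.

Step 9
Reactants: 11 5,7,3′,4′-tetra-O-benzyl-(−)-epicatechin; 13 3,4,5-tris(benzyloxy)benzoic acid
Product: 15 hepta-O-benzyl-(−)-epicatechin 3-O-gallate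
Conditions: DCC, DMAP (cat.), CH2Cl2, rt
Reagents that add atoms: none
Why: Steglich esterification of the axial 3-hydroxyl of a second portion of 11 with the protected gallic acid, which touches no stereocentre and makes the lower unit from the same intermediate as the upper one.

Step 10
Reactants: 15 hepta-O-benzyl-(−)-epicatechin 3-O-gallate
Product: 16 8-bromo-hepta-O-benzyl-(−)-epicatechin 3-O-gallate
Conditions: NBS (1.05 equiv), CH2Cl2, −40 → 0 °C
Reagents that add atoms: N-bromosuccinimide, O=C1CCC(=O)N1Br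
Why: Electrophilic aromatic bromination: C8 is the most nucleophilic position of the 5,7-dialkoxy ring A, so one equivalent of NBS should cap it and leave C6 as the only nucleophilic site for step 11.

Step 11
Reactants: 14 4β-(2-ethoxyethoxy)-5,7,3′,4′-tetra-O-benzyl-(−)-epicatechin 3-O-[3,4,5-tris(benzyloxy)benzoate]; 16 8-bromo-hepta-O-benzyl-(−)-epicatechin 3-O-gallate
Product: 17 tetradeca-O-benzyl-8-bromo derivative of the target (upper unit C4 bonded 4β to C6 of the brominated lower unit)
Conditions: Me3SiOTf (0.2 equiv), 16 (3 equiv), CH2Cl2, −78 → −40 °C; then aq. NaHCO3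
Reagents that add atoms: none
Why: Lewis-acid-promoted Friedel–Crafts alkylation: Me3SiOTf ionizes the C4 ether of 14 and C6 of 16 (C8 being blocked by bromine) should attack the C4 cation anti to the pseudo-axial 3-O-galloyl group, which sets the 4β configuration (3,4-trans, the centre that is S in the target) and the 4→6 linkage.

Step 12
Reactants: 17 tetradeca-O-benzyl-8-bromo derivative of the target
Product: 18 procyanidin B-5 3,3′-di-O-gallate
Conditions: H2 (1 atm), Pd(OH)2/C, Et3N (1.5 equiv), THF/MeOH, rt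
Reagents that add atoms: none
Why: Palladium-catalysed hydrogenolysis should cleave the fourteen benzyl ethers and the aryl C–Br bond, while Et3N takes up HBr so that the acid-labile interflavan bond and the esters survive.

Compound list
1 | 2,4,6-trifluorobenzaldehyde | O=Cc1c(F)cc(F)cc1F | starting material
2 | 4,6-bis(benzyloxy)-2-fluorobenzaldehyde | O=Cc1c(F)cc(OCc2ccccc2)cc1OCc1ccccc1 | intermediate
3 | methyl 3,4-bis(benzyloxy)benzoate | COC(=O)c1ccc(OCc2ccccc2)c(OCc2ccccc2)c1 | starting material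
4 | diethyl (methoxymethyl)phosphonate | CCOP(=O)(COC)OCC | starting material
5 | diethyl {2-[3,4-bis(benzyloxy)phenyl]-1-methoxy-2-oxoethyl}phosphonate (racemic) | CCOP(=O)(OCC)C(OC)C(=O)c1ccc(OCc2ccccc2)c(OCc2ccccc2)c1 | intermediate
6 | diethyl {(2R)-2-[3,4-bis(benzyloxy)phenyl]-2-hydroxy-1-methoxyethyl}phosphonate (C1 undefined) | CCOP(=O)(OCC)C(OC)[C@H](O)c1ccc(OCc2ccccc2)c(OCc2ccccc2)c1 | intermediate
7 | diethyl {(2R)-2-[3,4-bis(benzyloxy)phenyl]-2-[3,5-bis(benzyloxy)-2-formylphenoxy]-1-methoxyethyl}phosphonate (C1 undefined) | CCOP(=O)(OCC)C(OC)[C@H](Oc1cc(OCc2ccccc2)cc(OCc2ccccc2)c1C=O)c1ccc(OCc2ccccc2)c(OCc2ccccc2)c1 | intermediate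
8 | diethyl {(2R)-5,7-bis(benzyloxy)-2-[3,4-bis(benzyloxy)phenyl]-4-hydroxy-3-methoxy-3,4-dihydro-2H-chromen-3-yl}phosphonate (as potassium alkoxide in the flask; C3 and C4 undefined) | CCOP(=O)(OCC)C1(OC)C(O)c2c(OCc3ccccc3)cc(OCc3ccccc3)cc2O[C@@H]1c1ccc(OCc2ccccc2)c(OCc2ccccc2)c1 | intermediate
9 | (2R)-5,7-bis(benzyloxy)-2-[3,4-bis(benzyloxy)phenyl]-3-methoxy-2H-chromene | COC1=Cc2c(OCc3ccccc3)cc(OCc3ccccc3)cc2O[C@@H]1c1ccc(OCc2ccccc2)c(OCc2ccccc2)c1 | intermediate
10 | (2R)-5,7-bis(benzyloxy)-2-[3,4-bis(benzyloxy)phenyl]chroman-3-one | O=C1Cc2c(OCc3ccccc3)cc(OCc3ccccc3)cc2O[C@@H]1c1ccc(OCc2ccccc2)c(OCc2ccccc2)c1 | intermediate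
11 | (2R,3R)-5,7-bis(benzyloxy)-2-[3,4-bis(benzyloxy)phenyl]chroman-3-ol (5,7,3′,4′-tetra-O-benzyl-(−)-epicatechin) | O[C@@H]1Cc2c(OCc3ccccc3)cc(OCc3ccccc3)cc2O[C@@H]1c1ccc(OCc2ccccc2)c(OCc2ccccc2)c1 | intermediate
12 | 4β-(2-ethoxyethoxy)-5,7,3′,4′-tetra-O-benzyl-(−)-epicatechin (2,3-cis, 3,4-trans) | O[C@@H]1[C@@H](OCCOCC)c2c(OCc3ccccc3)cc(OCc3ccccc3)cc2O[C@@H]1c1ccc(OCc2ccccc2)c(OCc2ccccc2)c1 | intermediate
13 | 3,4,5-tris(benzyloxy)benzoic acid | OC(=O)c1cc(OCc2ccccc2)c(OCc2ccccc2)c(OCc2ccccc2)c1 | starting material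
14 | 4β-(2-ethoxyethoxy)-5,7,3′,4′-tetra-O-benzyl-(−)-epicatechin 3-O-[3,4,5-tris(benzyloxy)benzoate] | O=C(O[C@@H]1[C@@H](OCCOCC)c2c(OCc3ccccc3)cc(OCc3ccccc3)cc2O[C@@H]1c1ccc(OCc2ccccc2)c(OCc2ccccc2)c1)c1cc(OCc2ccccc2)c(OCc2ccccc2)c(OCc2ccccc2)c1 | intermediate
15 | hepta-O-benzyl-(−)-epicatechin 3-O-gallate | O=C(O[C@@H]1Cc2c(OCc3ccccc3)cc(OCc3ccccc3)cc2O[C@@H]1c1ccc(OCc2ccccc2)c(OCc2ccccc2)c1)c1cc(OCc2ccccc2)c(OCc2ccccc2)c(OCc2ccccc2)c1 | intermediate
16 | 8-bromo-hepta-O-benzyl-(−)-epicatechin 3-O-gallate | O=C(O[C@@H]1Cc2c(OCc3ccccc3)cc(OCc3ccccc3)c(Br)c2O[C@@H]1c1ccc(OCc2ccccc2)c(OCc2ccccc2)c1)c1cc(OCc2ccccc2)c(OCc2ccccc2)c(OCc2ccccc2)c1 | intermediate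
17 | tetradeca-O-benzyl-8-bromo derivative of the target (4β→6 dimer, bromine at C8 of the lower unit) | O=C(O[C@@H]1[C@@H](c2c(OCc3ccccc3)c(Br)c3c(c2OCc2ccccc2)C[C@@H](OC(=O)c2cc(OCc4ccccc4)c(OCc4ccccc4)c(OCc4ccccc4)c2)[C@@H](c2ccc(OCc4ccccc4)c(OCc4ccccc4)c2)O3)c2c(OCc3ccccc3)cc(OCc3ccccc3)cc2O[C@@H]1c1ccc(OCc2ccccc2)c(OCc2ccccc2)c1)c1cc(OCc2ccccc2)c(OCc2ccccc2)c(OCc2ccccc2)c1 | intermediate
18 | procyanidin B-5 3,3′-di-O-gallate | O=C(O[C@@H]1[C@@H](c2c(O)cc3c(c2O)C[C@@H](OC(=O)c2cc(O)c(O)c(O)c2)[C@@H](c2ccc(O)c(O)c2)O3)c2c(O)cc(O)cc2O[C@@H]1c1ccc(O)c(O)c1)c1cc(O)c(O)c(O)c1 | target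

Total step count: 12. Longest linear sequence: 9 steps (steps 2, 3, 4, 5, 6, 7, 8, 11, 12). Compound 11 is divided between the upper-unit branch (steps 7 and 8) and the lower-unit branch (steps 9 and 10).

Steps most likely to fail

Step 4. β-Elimination of the aryloxide from the C3 carbanion of 7, or Horner-type fragmentation of the β-oxido phosphonate of 6 before O-arylation, may outrun the ring closure; the hindered secondary alkoxide may also arylate slowly. The fallback makes the two bonds in the opposite order, in separate known steps, setting out from 6 and 2. The hydroxyl of 6 is silylated (t-BuMe2SiCl, imidazole, DMF) to the silyl ether F1. F1 is lithiated at C1 with LiN(i-Pr)2 and condensed with aldehyde 2 in an intermolecular Horner–Wadsworth–Emmons olefination (THF, −78 °C → reflux) to the E enol ether F2, the isomer with ring A cis to C2; any Z isomer is equilibrated with catalytic iodine. Bu4NF frees the alcohol F3. Its potassium alkoxide (KH, 18-crown-6, THF, 50 °C) closes the pyran by intramolecular SNAr on the unactivated aryl fluoride, a ring closure of the type used for 5,7-dialkoxyflavans, and this returns to the route at 9.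

Step 11. Self-condensation of the cation from 14 with the unblocked, more nucleophilic C8 of a second molecule of 14 may compete with attack by the hindered, bromine-deactivated C6 of 16. The fallback caps the electrophile as well, setting out from 14. NBS (CH2Cl2, −40 °C) gives the 8-bromo electrophile F4. Me3SiOTf-promoted coupling of F4 with 16 gives the dibromo dimer F5. Hydrogenolysis as in step 12 removes both bromines and all benzyl groups and returns to the route at 18.

Step 12. Poisoning of the catalyst by bromide, incomplete cleavage of fourteen benzyl ethers on a crowded dimer, or scission of the doubly benzylic C4–C6 bond during a long hydrogenation may leave partly protected or cleaved material. The fallback separates the two tasks, setting out from 17. Radical-chain reduction of the aryl bromide (Bu3SnH, AIBN, toluene, 90 °C) gives the bromine-free tetradeca-O-benzyl dimer F6. Hydrogenolysis of F6 over Pd(OH)2/C (H2, THF/MeOH/H2O, rt), now without amine or bromide in the flask, returns to the route at 18.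

Further compounds
F1 | step 4 | diethyl {(2R)-2-[3,4-bis(benzyloxy)phenyl]-2-[(tert-butyldimethylsilyl)oxy]-1-methoxyethyl}phosphonate (C1 undefined) | CCOP(=O)(OCC)C(OC)[C@H](O[Si](C)(C)C(C)(C)C)c1ccc(OCc2ccccc2)c(OCc2ccccc2)c1
F2 | step 4 | tert-butyl{[(1R,2E)-1-[3,4-bis(benzyloxy)phenyl]-3-[4,6-bis(benzyloxy)-2-fluorophenyl]-2-methoxyprop-2-en-1-yl]oxy}dimethylsilane | CO/C(=C/c1c(F)cc(OCc2ccccc2)cc1OCc1ccccc1)[C@H](O[Si](C)(C)C(C)(C)C)c1ccc(OCc2ccccc2)c(OCc2ccccc2)c1
F3 | step 4 | (1R,2E)-1-[3,4-bis(benzyloxy)phenyl]-3-[4,6-bis(benzyloxy)-2-fluorophenyl]-2-methoxyprop-2-en-1-ol | CO/C(=C/c1c(F)cc(OCc2ccccc2)cc1OCc1ccccc1)[C@H](O)c1ccc(OCc2ccccc2)c(OCc2ccccc2)c1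
F4 | step 11 | 8-bromo-4β-(2-ethoxyethoxy)-5,7,3′,4′-tetra-O-benzyl-(−)-epicatechin 3-O-[3,4,5-tris(benzyloxy)benzoate] | O=C(O[C@@H]1[C@@H](OCCOCC)c2c(OCc3ccccc3)cc(OCc3ccccc3)c(Br)c2O[C@@H]1c1ccc(OCc2ccccc2)c(OCc2ccccc2)c1)c1cc(OCc2ccccc2)c(OCc2ccccc2)c(OCc2ccccc2)c1
F5 | step 11 | tetradeca-O-benzyl-8,8′-dibromo derivative of the target (bromine at C8 of both units) | O=C(O[C@@H]1[C@@H](c2c(OCc3ccccc3)c(Br)c3c(c2OCc2ccccc2)C[C@@H](OC(=O)c2cc(OCc4ccccc4)c(OCc4ccccc4)c(OCc4ccccc4)c2)[C@@H](c2ccc(OCc4ccccc4)c(OCc4ccccc4)c2)O3)c2c(OCc3ccccc3)cc(OCc3ccccc3)c(Br)c2O[C@@H]1c1ccc(OCc2ccccc2)c(OCc2ccccc2)c1)c1cc(OCc2ccccc2)c(OCc2ccccc2)c(OCc2ccccc2)c1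
F6 | step 12 | tetradeca-O-benzyl-procyanidin B-5 3,3′-di-O-gallate (bromine-free protected dimer) | O=C(O[C@@H]1[C@@H](c2c(OCc3ccccc3)cc3c(c2OCc2ccccc2)C[C@@H](OC(=O)c2cc(OCc4ccccc4)c(OCc4ccccc4)c(OCc4ccccc4)c2)[C@@H](c2ccc(OCc4ccccc4)c(OCc4ccccc4)c2)O3)c2c(OCc3ccccc3)cc(OCc3ccccc3)cc2O[C@@H]1c1ccc(OCc2ccccc2)c(OCc2ccccc2)c1)c1cc(OCc2ccccc2)c(OCc2ccccc2)c(OCc2ccccc2)c1
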